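**A direct plan and its weak points**

A direct plan would condense two molecules of 4-hydroxybenzaldehyde A1 with pentane-2,4-dione A2 under boron templating to the curcuminoid A3, hydrogenate both alkenes and both carbonyls of A3 in one charge with the chiral catalyst RuCl2[(R)-BINAP] to the (3R,5R)-diol A4, and monoacetylate A4.
- The fourfold hydrogenation of A3 would be weak: one catalyst must saturate two alkenes and then reduce an enolised β-diketone twice with facial control, beside free phenols. Both stereocentres hang on a cascade without precedent on a cross-conjugated dienyl diketone, and each facial error is lost as the meso diol.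
- The skeleton-building condensation of A1 with A2 would be weak: it makes two alkenes and two ketones that the target does not contain, so four unsaturations must be removed before any stereocentre exists.
- The monoacetylation of A4 would be weak: one of two secondary hydroxyls must be acylated in a tetraol beside two more acidic phenols, which needs a detour through a cyclic orthoester and builds nothing.

**Retrosynthetic overview of the new route**

Target numbering: chain C1–C7, OAc on C3, OH on C5, 4-hydroxyphenyl on C1 and C7; there is no ring to form.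
The unit C3(OAc)–C4H2–C5(OH) is read as the product of a Tishchenko disproportionation: the acetyl group on O3 and the hydrogen on C5 come from one molecule of acetaldehyde. A SmI2-catalysed Evans–Tishchenko reduction of an (R)-β-hydroxy ketone delivers both, setting C5 by 1,3-induction and placing the acetate in the same operation.
The β-hydroxy ketone is cut at C3–C4 into two arylpropyl halves, benzylated raspberry ketone and a 3-arylpropanal, joined by a catalytic enantioselective Mukaiyama aldol that sets C3.
No alkene or diketone is made and removed, no diol is ever free, and no hydroxyl has to be told from another: the twofold axis of the diol core makes any acetyl shift degenerate.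

Key step: step 5

Assumption: the D-tryptophan-derived oxazaborolidinone is taken to expose the Si face of the bound aldehyde (the L-series being Re-selective); the sense would be checked on 10 by Mosher ester analysis and the L-tryptophan catalyst used if it were found reversed.

**Route**

Step 1
Reactants: 1 4-(4-hydroxyphenyl)butan-2-one (raspberry ketone)
Product: 2 4-[4-(benzyloxy)phenyl]butan-2-one
Conditions: BnBr (1.1 equiv), K2CO3 (1.5 equiv), acetone, reflux, 6 h
Reagents that add atoms: benzyl bromide BrCc1ccccc1
Why: Williamson ether synthesis, in which carbonate ionises only the phenol so that O-benzylation outruns any alkylation of the ketone, and no stereocentre is involved.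

Step 2
Reactants: 3 1-(benzyloxy)-4-iodobenzene; 4 prop-2-en-1-ol (allyl alcohol, 1.5 equiv)
Product: 6 3-[4-(benzyloxy)phenyl]propanal, via enol 5 (not isolated)
Conditions: Pd(OAc)2 (2 mol%), Bu4NCl (1.0 equiv), NaHCO3 (2.5 equiv), DMF, 40 °C, 16 h
Reagents that add atoms: none
Why: Heck reaction of an allylic alcohol under Jeffery conditions, in which oxidative addition of 3 to zerovalent palladium is followed by transfer of the aryl group to the terminal alkene carbon, β-hydride elimination toward the carbinol carbon gives enol 5, and tautomerisation gives the aldehyde, so the three-carbon arm is installed in one step with no stereocentre.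

Step 3
Reactants: 2 4-[4-(benzyloxy)phenyl]butan-2-one
Product: 8 trimethyl({4-[4-(benzyloxy)phenyl]but-1-en-2-yl}oxy)silane, via lithium enolate 7 (not isolated)
Conditions: LiN(iPr)2 (1.1 equiv), THF, −78 °C, 30 min; Me3SiCl (1.3 equiv), −78 °C to rt; pentane, filter, concentrate, use crude
Reagents that add atoms: chlorotrimethylsilane C[Si](C)(C)Cl
Why: Kinetic enolisation with a hindered lithium amide at −78 °C removes a proton from the methyl group and not from the internal CH2, and O-silylation traps the terminal enolate as the enol silane needed for a Mukaiyama aldol; no stereocentre.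

Step 4
Reactants: 8 trimethyl({4-[4-(benzyloxy)phenyl]but-1-en-2-yl}oxy)silane (1.3 equiv); 6 3-[4-(benzyloxy)phenyl]propanal
Product: 10 (5R)-1,7-bis[4-(benzyloxy)phenyl]-5-hydroxyheptan-3-one, via silyl ether 9 (not isolated)
Conditions: (4R)-2-butyl-4-(1H-indol-3-ylmethyl)-3-tosyl-1,3,2-oxazaborolidin-5-one (20 mol%, from N-tosyl-D-tryptophan and BuB(OH)2), EtCN, −78 °C, 14 h; then 1 M HCl, THF, 0 °C; recrystallise
Reagents that add atoms: none
Why: Catalytic enantioselective Mukaiyama aldol addition that joins the methyl carbon of 2 (C4 of the target) to the formyl carbon of 6 (C3 of the target): the aldehyde binds to boron, the indole ring covers one face of the formyl group, and the enol silane attacks the open Si face through an open transition state, which sets the carbinol centre as R; the precedent is the addition of methyl ketone enol silanes to unbranched aliphatic aldehydes with this catalyst class, mild acid cleaves silyl ether 9, and recrystallisation should raise the enantiomeric purity if needed.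

Step 5
Reactants: 10 (5R)-1,7-bis[4-(benzyloxy)phenyl]-5-hydroxyheptan-3-one
Product: 12 (3R,5R)-1,7-bis[4-(benzyloxy)phenyl]-5-hydroxyheptan-3-yl acetate, via acetaldehyde hemiacetal 11 (not isolated)
Conditions: MeCHO (8 equiv, freshly distilled), SmI2 (0.25 equiv, 0.1 M in THF), THF, −10 °C, 2 h; sat. NaHCO3
Reagents that add atoms: acetaldehyde CC=O
Why: Evans–Tishchenko reduction, used as the known reaction type itself: the trivalent samarium alkoxide formed from SmI2 and acetaldehyde exchanges onto the hydroxyl of 10, which adds to acetaldehyde to give hemiacetal 11. Samarium then binds the ketone oxygen, and the hemiacetal C–H is passed as hydride to the ketone carbon through a chair-like six-membered array (H, hemiacetal carbon, oxygen, carbinol carbon, CH2, ketone carbon), the hemiacetal carbon leaving as the acetate carbonyl. No ring is closed. The new stereocentre (C5 of 12, the former ketone carbon) is controlled by the resident (R)-carbinol centre (C3 of 12): with both chain substituents equatorial in the chair, the new hydroxyl lies anti to the existing C–O bond, which for this constitution is the R,R arrangement. The step needs anti over syn reduction and acetylation of exactly one of two secondary oxygens while no phenol is touched; the first follows from the cyclic transition state, the second from the fact that only the oxygen that carried the hydride donor becomes the ester, and the third from the benzyl ethers. A later 1,3-acetyl shift, the usual erosion of this reaction, cannot change the product, because the two hydroxyls of the underlying diol are exchanged by its twofold axis.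

Step 6
Reactants: 12 (3R,5R)-1,7-bis[4-(benzyloxy)phenyl]-5-hydroxyheptan-3-yl acetate
Product: 13 (3R,5R)-5-hydroxy-1,7-bis(4-hydroxyphenyl)heptan-3-yl acetate (CNP0132544.1)
Conditions: H2 (1 atm), 10% Pd/C, EtOAc, rt, 4 h
Reagents that add atoms: none
Why: Hydrogenolysis of the two aryl benzyl ethers over palladium on carbon should free both phenols under neutral conditions that leave the secondary acetate, the secondary alcohol and both stereocentres (neither is benzylic) untouched.

**Compound list**

1 | 4-(4-hydroxyphenyl)butan-2-one (raspberry ketone) | CC(=O)CCc1ccc(O)cc1 | starting material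
2 | 4-[4-(benzyloxy)phenyl]butan-2-one | CC(=O)CCc1ccc(OCc2ccccc2)cc1 | intermediate
3 | 1-(benzyloxy)-4-iodobenzene | Ic1ccc(OCc2ccccc2)cc1 | starting material
4 | prop-2-en-1-ol (allyl alcohol) | C=CCO | starting material
5 | 3-[4-(benzyloxy)phenyl]prop-1-en-1-ol (enol, alkene geometry open) | OC=CCc1ccc(OCc2ccccc2)cc1 | intermediate
6 | 3-[4-(benzyloxy)phenyl]propanal | O=CCCc1ccc(OCc2ccccc2)cc1 | intermediate
7 | lithium 4-[4-(benzyloxy)phenyl]but-1-en-2-olate | [Li]OC(=C)CCc1ccc(OCc2ccccc2)cc1 | intermediate
8 | trimethyl({4-[4-(benzyloxy)phenyl]but-1-en-2-yl}oxy)silane | C=C(O[Si](C)(C)C)CCc1ccc(OCc2ccccc2)cc1 | intermediate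
9 | (5R)-1,7-bis[4-(benzyloxy)phenyl]-5-[(trimethylsilyl)oxy]heptan-3-one | O=C(CCc1ccc(OCc2ccccc2)cc1)C[C@H](O[Si](C)(C)C)CCc1ccc(OCc2ccccc2)cc1 | intermediate
10 | (5R)-1,7-bis[4-(benzyloxy)phenyl]-5-hydroxyheptan-3-one | O=C(CCc1ccc(OCc2ccccc2)cc1)C[C@H](O)CCc1ccc(OCc2ccccc2)cc1 | intermediate
11 | (5R)-1,7-bis[4-(benzyloxy)phenyl]-5-(1-hydroxyethoxy)heptan-3-one (present as its samarium alkoxide; hemiacetal carbon undefined) | CC(O)O[C@H](CCc1ccc(OCc2ccccc2)cc1)CC(=O)CCc1ccc(OCc2ccccc2)cc1 | intermediate
12 | (3R,5R)-1,7-bis[4-(benzyloxy)phenyl]-5-hydroxyheptan-3-yl acetate | CC(=O)O[C@H](CCc1ccc(OCc2ccccc2)cc1)C[C@H](O)CCc1ccc(OCc2ccccc2)cc1 | intermediate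
13 | (3R,5R)-5-hydroxy-1,7-bis(4-hydroxyphenyl)heptan-3-yl acetate (CNP0132544.1) | CC(=O)O[C@H](CCc1ccc(O)cc1)C[C@H](O)CCc1ccc(O)cc1 | target

**Step count and risks**

Total step count: 6. Longest linear sequence: 5 (steps 1, 3, 4, 5, 6).

Steps most likely to fail:

1. Step 4 (aldol). Facial discrimination on a flexible, unbranched aldehyde may be insufficient, and the enolisable aldehyde may self-condense before the enol silane adds. The fallback sets the carbinol by hydrogenation instead; it sets out from 6 and comes back at 10. Roskamp homologation of 6 (ethyl diazoacetate, SnCl2 10 mol%, CH2Cl2) would give ethyl 5-[4-(benzyloxy)phenyl]-3-oxopentanoate F1. Noyori hydrogenation (RuCl2[(R)-BINAP], H2 50 atm, EtOH, 50 °C), in the sense established for β-keto esters, would give ethyl (3R)-5-[4-(benzyloxy)phenyl]-3-hydroxypentanoate F2. Amidation (MeNHOMe·HCl, iPrMgCl, THF, −20 °C) would give the Weinreb amide (3R)-5-[4-(benzyloxy)phenyl]-3-hydroxy-N-methoxy-N-methylpentanamide F3. Commercial 1-(benzyloxy)-4-(2-bromoethyl)benzene F4 with Mg in THF would give {2-[4-(benzyloxy)phenyl]ethyl}magnesium bromide F5, and 2.5 equiv of F5 added to F3 should give 10.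

2. Step 5 (Evans–Tishchenko). Retro-aldol cleavage of the samarium aldolate, consumption of acetaldehyde by self-condensation, or deactivation of the catalyst may stop the hydride transfer short of completion. The fallback separates reduction and acylation; it sets out from 10 and comes back at 12. Hydroxyl-directed Evans–Saksena reduction (Me4NBH(OAc)3, MeCN–AcOH, −30 °C) would give (3R,5R)-1,7-bis[4-(benzyloxy)phenyl]heptane-3,5-diol F6. Orthoester exchange (MeC(OMe)3, pyridinium p-toluenesulfonate, CH2Cl2) would give (4R,6R)-4,6-bis{2-[4-(benzyloxy)phenyl]ethyl}-2-methoxy-2-methyl-1,3-dioxane F7, and addition of water would open it to 12. Either opening gives the same monoacetate because F6 has a twofold axis.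

3. Step 2 (Heck). Arylation at the internal alkene carbon, stalling at the cinnamyl alcohol stage, or base-induced self-condensation of the aldehyde may lower the amount of usable 6. The fallback forms the aryl–carbon bond by a polar route; it sets out from 3 and comes back at 6. Iodine–lithium exchange (n-BuLi, THF, −78 °C) would give [4-(benzyloxy)phenyl]lithium F8. Ring opening of oxetane (BF3·OEt2, −78 °C) would give 3-[4-(benzyloxy)phenyl]propan-1-ol F9, and Dess–Martin periodinane in CH2Cl2 should oxidise F9 to 6.

**Further compounds**

F1 | step 4 | ethyl 5-[4-(benzyloxy)phenyl]-3-oxopentanoate | CCOC(=O)CC(=O)CCc1ccc(OCc2ccccc2)cc1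
F2 | step 4 | ethyl (3R)-5-[4-(benzyloxy)phenyl]-3-hydroxypentanoate | CCOC(=O)C[C@H](O)CCc1ccc(OCc2ccccc2)cc1
F3 | step 4 | (3R)-5-[4-(benzyloxy)phenyl]-3-hydroxy-N-methoxy-N-methylpentanamide | CON(C)C(=O)C[C@H](O)CCc1ccc(OCc2ccccc2)cc1
F4 | step 4 | 1-(benzyloxy)-4-(2-bromoethyl)benzene | BrCCc1ccc(OCc2ccccc2)cc1
F5 | step 4 | {2-[4-(benzyloxy)phenyl]ethyl}magnesium bromide | Br[Mg]CCc1ccc(OCc2ccccc2)cc1
F6 | step 5 | (3R,5R)-1,7-bis[4-(benzyloxy)phenyl]heptane-3,5-diol | O[C@H](CCc1ccc(OCc2ccccc2)cc1)C[C@H](O)CCc1ccc(OCc2ccccc2)cc1
F7 | step 5 | (4R,6R)-4,6-bis{2-[4-(benzyloxy)phenyl]ethyl}-2-methoxy-2-methyl-1,3-dioxane | COC1(C)O[C@H](CCc2ccc(OCc3ccccc3)cc2)C[C@@H](CCc2ccc(OCc3ccccc3)cc2)O1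
F8 | step 2 | [4-(benzyloxy)phenyl]lithium | [Li]c1ccc(OCc2ccccc2)cc1
F9 | step 2 | 3-[4-(benzyloxy)phenyl]propan-1-ol | OCCCc1ccc(OCc2ccccc2)cc1
A1 | direct plan | 4-hydroxybenzaldehyde | O=Cc1ccc(O)cc1
A2 | direct plan | pentane-2,4-dione | CC(=O)CC(C)=O
A3 | direct plan | (1E,6E)-1,7-bis(4-hydroxyphenyl)hepta-1,6-diene-3,5-dione | O=C(/C=C/c1ccc(O)cc1)CC(=O)/C=C/c1ccc(O)cc1
A4 | direct plan | (3R,5R)-1,7-bis(4-hydroxyphenyl)heptane-3,5-diol | O[C@H](CCc1ccc(O)cc1)C[C@H](O)CCc1ccc(O)cc1
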